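The route rests on cutting the bond between C-2 of the 5-methylphenoxy ring (the aryl carbon ortho to the diaryl-ether oxygen and para to the ring methyl) and the benzylic methine C-2 of its 6-methylhept-5-en-2-yl chain. That methine bears only H, CH3 and the homoprenyl CH2, so it is the carbinol carbon of (R)-sulcatol in disguise: C–O becomes C–Sn with inversion, then C–aryl with retention. The key step, a stereoretentive Stille coupling of the (S)-sec-alkyl carbastannatrane, joins the whole C8 chain to an aryl bromide that is the MOM-protected diaryl ether already carrying the other (S) side chain, and completes the carbon skeleton in one operation.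

Key step: step 8

Remark: (R)-6-methylhept-5-en-2-ol of high enantiomeric purity is taken as a purchasable starting material. Both stereocentres of the target are (S), and each derives from this alcohol by one inversion (C–O to C–Sn) and one retention (C–Sn to C–aryl).

Step 1
Reactants: 1 (2R)-6-methylhept-5-en-2-ol
Product: 2 (2R)-6-methylhept-5-en-2-yl methanesulfonate
Conditions: MsCl, Et3N, CH2Cl2, 0 °C
Reagents that add atoms: methanesulfonyl chloride, CS(=O)(=O)Cl
Why: O-sulfonylation (mesylation) does not touch the C–O stereocentre and should give a secondary sulfonate ready for SN2 displacement.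

Step 2
Reactants: 2 (2R)-6-methylhept-5-en-2-yl methanesulfonate; 3 5-chloro-1-aza-5-stannabicyclo[3.3.3]undecane
Product: 5 5-[(2S)-6-methylhept-5-en-2-yl]-1-aza-5-stannabicyclo[3.3.3]undecane, via stannatranyl lithium 4 (not isolated)
Conditions: 3, lithium naphthalenide (2 equiv), THF, −78 °C; then 2, −78 °C → rt
Reagents that add atoms: none
Why: Two-electron reduction of the Sn–Cl bond should give the stannyl anion, which displaces the secondary mesylate by SN2 with inversion, so the (R) C–O centre becomes the (S) C–Sn centre (nucleophilic stannylation of an alkyl sulfonate).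

Step 3
Reactants: 6 4-fluoro-3-methylbenzaldehyde; 7 2-bromo-5-methylphenol
Product: 8 4-(2-bromo-5-methylphenoxy)-3-methylbenzaldehyde
Conditions: K2CO3, DMF, 130 °C
Reagents that add atoms: none
Why: The para-formyl group activates the fluoride for SNAr by the phenoxide, and the aryl bromide is inert in the absence of a metal catalyst.

Step 4
Reactants: 8 4-(2-bromo-5-methylphenoxy)-3-methylbenzaldehyde
Product: 10 4-(2-bromo-5-methylphenoxy)-3-methylphenol, via aryl formate 9 (not isolated)
Conditions: mCPBA, CH2Cl2, rt; then K2CO3 (cat.), MeOH, rt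
Reagents that add atoms: mCPBA, OOC(=O)c1cccc(Cl)c1
Why: In this Baeyer–Villiger (Dakin-type) oxidation the electron-rich para-aryloxyphenyl group should migrate in preference to hydrogen, and methanolysis of the formate frees the phenol.

Step 5
Reactants: 10 4-(2-bromo-5-methylphenoxy)-3-methylphenol
Product: 11 4-(2-bromo-5-methylphenoxy)-2-iodo-5-methylphenol
Conditions: NIS (1.0 equiv), p-TsOH (cat.), MeCN, 0 °C → rt
Reagents that add atoms: N-iodosuccinimide, O=C1CCC(=O)N1I
Why: Electrophilic aromatic iodination should occur on the phenol ring (the far stronger activator), ortho to OH because para is blocked, and at the ortho site para to the ring methyl because the other lies between OH and CH3.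

Step 6
Reactants: 11 4-(2-bromo-5-methylphenoxy)-2-iodo-5-methylphenol
Product: 12 1-(2-bromo-5-methylphenoxy)-5-iodo-4-(methoxymethoxy)-2-methylbenzene
Conditions: MOMCl, i-Pr2NEt, CH2Cl2, 0 °C → rt
Reagents that add atoms: chloromethyl methyl ether, COCCl
Why: O-alkylation to the MOM acetal masks the acidic phenol with a small group that is stable to Pd(0), Cu(I) and fluoride in the two couplings that follow.

Step 7
Reactants: 12 1-(2-bromo-5-methylphenoxy)-5-iodo-4-(methoxymethoxy)-2-methylbenzene; 5 5-[(2S)-6-methylhept-5-en-2-yl]-1-aza-5-stannabicyclo[3.3.3]undecane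
Product: 13 1-(2-bromo-5-methylphenoxy)-4-(methoxymethoxy)-2-methyl-5-[(2S)-6-methylhept-5-en-2-yl]benzene
Conditions: 5 (1.05 equiv), Pd(dba)2 (5 mol%), JackiePhos (10 mol%), CuCl, KF, MeCN, 45 °C
Reagents that add atoms: none
Why: Oxidative addition of Pd(0) is faster at C–I than at C–Br and the secondary alkyl group of 5 is transferred with retention, so the (S) C–Sn centre becomes the (S) ring-A benzylic centre under reagent control (stereoretentive Stille coupling of a secondary alkyl stannatrane); any coupling at C–Br only anticipates step 8 because both side chains are identical.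

Step 8
Reactants: 13 1-(2-bromo-5-methylphenoxy)-4-(methoxymethoxy)-2-methyl-5-[(2S)-6-methylhept-5-en-2-yl]benzene; 5 5-[(2S)-6-methylhept-5-en-2-yl]-1-aza-5-stannabicyclo[3.3.3]undecane
Product: 14 1-(methoxymethoxy)-5-methyl-2-[(2S)-6-methylhept-5-en-2-yl]-4-{5-methyl-2-[(2S)-6-methylhept-5-en-2-yl]phenoxy}benzene
Conditions: 5 (1.5 equiv), Pd(dba)2 (5 mol%), JackiePhos (10 mol%), CuCl (2 equiv), KF (2 equiv), MeCN, 60 °C
Reagents that add atoms: none
Why: Pd(0)/JackiePhos inserts into the ring-B C–Br bond of 13, the only aryl halide left, and the secondary alkyl group of 5, whose apical C–Sn bond is weakened by transannular N→Sn donation, is passed on with Cu(I)/fluoride assistance through a closed, front-side SE2 transition state before C–C reductive elimination. The closest known reaction type is the stereoretentive Stille coupling of secondary alkyl azastannatranes (carbastannatranes) with aryl halides; no ring is closed. The new benzylic stereocentre is controlled by the reagent alone: the (S) C–Sn centre, made from (R)-sulcatol by SN2 inversion, is transferred with retention to the (S) C–aryl centre, independent of the remote ring-A stereocentre. The step needs (i) exclusive transfer of the secondary alkyl group over the three cage CH2 groups, secured by the atrane activation of the apical substituent, (ii) reductive elimination faster than β-hydride elimination and re-insertion, which would move palladium along the chain or erode configuration, secured by the bulky, electron-poor JackiePhos ligand, and (iii) tolerance of the MOM acetal and both trisubstituted alkenes, which are inert to Pd(0), Cu(I) and fluoride. The diaryl-ether oxygen ortho to the C–Br bond is a small, unbranched substituent at the reacting carbon, so the coupling site should remain accessible.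

Step 9
Reactants: 14 1-(methoxymethoxy)-5-methyl-2-[(2S)-6-methylhept-5-en-2-yl]-4-{5-methyl-2-[(2S)-6-methylhept-5-en-2-yl]phenoxy}benzene
Product: 15 5-methyl-2-[(2S)-6-methylhept-5-en-2-yl]-4-{5-methyl-2-[(2S)-6-methylhept-5-en-2-yl]phenoxy}phenol
Conditions: p-TsOH·H2O (cat.), MeOH, 40 °C
Reagents that add atoms: none
Why: Acid-catalysed transacetalisation with methanol cleaves the labile phenolic MOM ether under conditions mild enough to leave the trisubstituted alkenes and the non-epimerisable benzylic C–H stereocentres untouched.

Compound list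
1 | (2R)-6-methylhept-5-en-2-ol, (R)-sulcatol | C[C@@H](O)CCC=C(C)C | starting material
2 | (2R)-6-methylhept-5-en-2-yl methanesulfonate | C[C@@H](OS(C)(=O)=O)CCC=C(C)C | intermediate
3 | 5-chloro-1-aza-5-stannabicyclo[3.3.3]undecane | Cl[Sn]12CCCN(CCC1)CCC2 | starting material
4 | 5-lithio-1-aza-5-stannabicyclo[3.3.3]undecane (stannatranyl lithium) | [Li][Sn]12CCCN(CCC1)CCC2 | intermediate (not isolated)
5 | 5-[(2S)-6-methylhept-5-en-2-yl]-1-aza-5-stannabicyclo[3.3.3]undecane | C[C@H]([Sn]12CCCN(CCC1)CCC2)CCC=C(C)C | intermediate
6 | 4-fluoro-3-methylbenzaldehyde | Cc1cc(C=O)ccc1F | starting material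
7 | 2-bromo-5-methylphenol | Cc1ccc(Br)c(O)c1 | starting material
8 | 4-(2-bromo-5-methylphenoxy)-3-methylbenzaldehyde | Cc1cc(C=O)ccc1Oc1cc(C)ccc1Br | intermediate
9 | 4-(2-bromo-5-methylphenoxy)-3-methylphenyl formate | Cc1cc(OC=O)ccc1Oc1cc(C)ccc1Br | intermediate (not isolated)
10 | 4-(2-bromo-5-methylphenoxy)-3-methylphenol | Cc1cc(O)ccc1Oc1cc(C)ccc1Br | intermediate
11 | 4-(2-bromo-5-methylphenoxy)-2-iodo-5-methylphenol | Cc1cc(O)c(I)cc1Oc1cc(C)ccc1Br | intermediate
12 | 1-(2-bromo-5-methylphenoxy)-5-iodo-4-(methoxymethoxy)-2-methylbenzene | Cc1cc(OCOC)c(I)cc1Oc1cc(C)ccc1Br | intermediate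
13 | 1-(2-bromo-5-methylphenoxy)-4-(methoxymethoxy)-2-methyl-5-[(2S)-6-methylhept-5-en-2-yl]benzene | CC(C)=CCC[C@H](C)c1cc(Oc2cc(C)ccc2Br)c(C)cc1OCOC | intermediate
14 | 1-(methoxymethoxy)-5-methyl-2-[(2S)-6-methylhept-5-en-2-yl]-4-{5-methyl-2-[(2S)-6-methylhept-5-en-2-yl]phenoxy}benzene | CC(C)=CCC[C@H](C)c1cc(Oc2cc(C)ccc2[C@@H](C)CCC=C(C)C)c(C)cc1OCOC | intermediate
15 | 5-methyl-2-[(2S)-6-methylhept-5-en-2-yl]-4-{5-methyl-2-[(2S)-6-methylhept-5-en-2-yl]phenoxy}phenol | CC(C)=CCC[C@H](C)c1cc(Oc2cc(C)ccc2[C@@H](C)CCC=C(C)C)c(C)cc1O | target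

Total step count: 9. Longest linear sequence: 7 steps (steps 3 to 9, from 6 and 7).

Steps most likely to fail

Step 8 (key step). Transfer of the secondary alkyl group to the hindered ortho-aryloxy arylpalladium may be slow, so that protodebromination or β-hydride elimination with chain isomerisation and loss of stereochemical fidelity takes over. The fallback sets out from 13 and comes back at 14, and makes the same bond by a boron-ate 1,2-shift instead of a palladium coupling. Bromine–lithium exchange on 13 (n-BuLi, THF, −78 °C), B(Oi-Pr)3 and then neopentyl glycol should give the aryl neopentylglycol boronate F1. Alcohol 1 is acylated (NaH, 2,4,6-triisopropylbenzoyl chloride, THF) to the (R)-configured 2,4,6-triisopropylbenzoate F2. F2 is lithiated with retention (s-BuLi, TMEDA, cyclopentyl methyl ether, −60 °C) and trapped by F1 with retention. On warming, the aryl group should migrate from boron to carbon with inversion and expel the benzoate, giving the tertiary benzylic boronic ester F3. Protodeboronation with retention (CsF, H2O, dioxane, 45 °C) should then deliver 14 with the (S) centre.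

Step 7. Oxidative addition may not discriminate fully between C–I and C–Br, and alkyl transfer next to the ortho acetal may be sluggish. The fallback sets out from 12 and comes back at 13. Iodine–magnesium exchange with i-PrMgCl·LiCl (THF, −40 °C) leaves the C–Br bond untouched. Quenching with B(OMe)3 and esterification with neopentyl glycol should give the ring-A aryl boronate F4. F4 is combined with lithiated F2 (made as described for step 8) to give, after the 1,2-aryl shift, the tertiary boronic ester F5. Protodeboronation with retention (CsF, H2O, dioxane, 45 °C) should give 13.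

Step 2. The basic stannyl anion may cause E2 elimination, or electron transfer to the sulfonate may give a radical path that lowers the configurational purity at C–Sn. The fallback sets out from 12 and comes back at 13, and replaces tin by boron. 5-Bromo-2-methylpent-2-ene is converted through its Grignard reagent and 2-isopropoxy-4,4,5,5-tetramethyl-1,3,2-dioxaborolane into the homoprenyl pinacol boronate F6. Ethyl N,N-diisopropylcarbamate is lithiated with s-BuLi/(−)-sparteine (Et2O, −78 °C) and homologated with F6 (retention at boron capture, inversion in the 1,2-shift) to the (R)-configured secondary pinacol boronate F7. KHF2 (MeOH/H2O) converts F7 into the potassium trifluoroborate F8. F8 is coupled with 12 in a stereoinvertive Suzuki–Miyaura coupling of an unactivated secondary alkyltrifluoroborate (Pd/P(t-Bu)3, K2CO3, toluene/H2O, 100 °C), which should give 13 with the (S) centre. The same reagent would then serve for the conversion of 13 into 14.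

Further compounds
F1 | step 8 | 2-{2-[4-(methoxymethoxy)-2-methyl-5-((2S)-6-methylhept-5-en-2-yl)phenoxy]-4-methylphenyl}-5,5-dimethyl-1,3,2-dioxaborinane | CC(C)=CCC[C@H](C)c1cc(Oc2cc(C)ccc2B3OCC(C)(C)CO3)c(C)cc1OCOC
F2 | step 8 | (2R)-6-methylhept-5-en-2-yl 2,4,6-triisopropylbenzoate | C[C@@H](OC(=O)c1c(C(C)C)cc(C(C)C)cc1C(C)C)CCC=C(C)C
F3 | step 8 | 2-{(2S)-2-[2-(4-(methoxymethoxy)-2-methyl-5-((2S)-6-methylhept-5-en-2-yl)phenoxy)-4-methylphenyl]-6-methylhept-5-en-2-yl}-5,5-dimethyl-1,3,2-dioxaborinane | CC(C)=CCC[C@H](C)c1cc(Oc2cc(C)ccc2[C@](C)(B3OCC(C)(C)CO3)CCC=C(C)C)c(C)cc1OCOC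
F4 | step 7 | 2-[5-(2-bromo-5-methylphenoxy)-2-(methoxymethoxy)-4-methylphenyl]-5,5-dimethyl-1,3,2-dioxaborinane | Cc1cc(OCOC)c(B2OCC(C)(C)CO2)cc1Oc1cc(C)ccc1Br
F5 | step 7 | 2-{(2S)-2-[5-(2-bromo-5-methylphenoxy)-2-(methoxymethoxy)-4-methylphenyl]-6-methylhept-5-en-2-yl}-5,5-dimethyl-1,3,2-dioxaborinane | CC(C)=CCC[C@@](C)(B3OCC(C)(C)CO3)c1cc(Oc2cc(C)ccc2Br)c(C)cc1OCOC
F6 | step 2 | 4,4,5,5-tetramethyl-2-(4-methylpent-3-en-1-yl)-1,3,2-dioxaborolane | CC(C)=CCCB1OC(C)(C)C(C)(C)O1
F7 | step 2 | 4,4,5,5-tetramethyl-2-[(2R)-6-methylhept-5-en-2-yl]-1,3,2-dioxaborolane | C[C@@H](B1OC(C)(C)C(C)(C)O1)CCC=C(C)C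
F8 | step 2 | potassium trifluoro[(2R)-6-methylhept-5-en-2-yl]borate | C[C@@H]([B-](F)(F)F)CCC=C(C)C.[K+]
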